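You asked for a quick number and hunched that the last readings would do, but at late times the excess can't be read directly: in the dusk run at 60.0 min the two hands sum to 6.00%, so the scatter puts about 24 percentage points on that excess.

| flask | left-handed substrate | right-handed substrate | reagent | racemization catalyst | added ligand | remark | time |
|---|---|---|---|---|---|---|---|
| winter | 0.80 M | 0.80 M | 1.6 M | 0.45 mM | 0.47 mM | run made earlier |  |
| noon | 0.80 M | 0.80 M | 1.6 M | 1 mM | 0.47 mM | run made earlier |  |
| dusk | 0.80 M | 0.80 M | 1.6 M | 2.3 mM | 0.47 mM | run made earlier |  |
| south-west | 0.80 M | 0.80 M | 1.60 M | 0.48 mM | 0.47 mM |  | 80 min |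
| east | 0.80 M | 0.80 M | 1.60 M | 2.0 mM | 0.47 mM |  | 80 min |

| run | time / min | right-handed substrate / % | left-handed substrate / % | left-handed product / % |
|---|---|---|---|---|
| winter | 12.0 | 17.0 | 8.3 | 41.5 |
| winter | 25.0 | 11.0 | 4.9 | 47.0 |
| winter | 30.0 | 11.6 | 5.3 | 49.5 |
| winter | 50.0 | 5.6 | 4.3 | 51.1 |
| winter | 60.0 | 5.0 | 3.2 | 52.1 |
| noon | 5.00 | 26.6 | 16.4 | 32.9 |
| noon | 15.0 | 15.3 | 9.4 | 44.0 |
| noon | 25.0 | 10.3 | 6.6 | 49.2 |
| noon | 40.0 | 6.8 | 3.1 | 52.7 |
| noon | 60.0 | 3.9 | 3.6 | 55.1 |
| dusk | 5.00 | 26.0 | 22.1 | 34.4 |
| dusk | 8.00 | 19.3 | 16.2 | 41.2 |
| dusk | 15.0 | 13.3 | 10.7 | 46.3 |
| dusk | 30.0 | 8.2 | 5.2 | 53.4 |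
| dusk | 60.0 | 4.1 | 1.9 | 55.1 |

(readings scatter by 1 percentage point)

- reagent is single-handed; left-handed substrate and right-handed substrate are mirror images of each other, charged as a racemate, each of them at the stated concentration
- the earlier runs were read with a standard deviation of 1 percentage point
- an excess is the difference of the two amounts in percent of their sum
- an excess is below zero if the other one leads
- the handed part of reagent does not stay in what it makes, so the products of the two hands are mirror images too

* which one finishes higher in excess of right-handed substrate over left-handed substrate among what is left of the two ("neither" within 2 percentage points) (south-west / east / neither)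
* excess of right-handed substrate over left-handed substrate among what is left of the two at the end, south-west
* excess of right-handed substrate over left-handed substrate among what is left of the two at the end, east

So we work with the fraction left. We take it that each turn uses one reagent and one substrate, and the reagent charge equals the two hands together, so the fraction of reagent left equals the fraction of substrate left. Its reciprocal then grows about linearly: the last winter reading gives a slope of 0.187 min⁻¹, so we reckon 6.28% left at 80 min.

Reagent sorts the hands and active catalyst wipes out the difference, and we expect the two to balance (a quasi-steady state). The pooled winter readings at 25.0 min and 30.0 min give an excess of 37.8% at 16.4% left, so 2.31 is the balance ratio, the excess divided by the fraction of reagent left. Dusk at 15.0 min and 30.0 min gives 15.0% at 18.7%, a ratio of 0.801.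

In that balance we expect the ratio to hold if active catalyst holds, and the excess to hold if catalyst falls as fast as reagent. South-west has 0.48 mM of catalyst against 0.45 mM in winter, and we place it between 14.5% and 37.8%; east has 2.0 mM against 2.3 mM in dusk, and we place it between 5.03% and 15.0%. Taking midpoints, we commit to 26.1% for south-west and 10.0% for east, so south-west finishes higher.

The forecast differs, naming east with 14% and 43%, on the ground for east: “then the catalyst dies and plain resolution drives it”. The flask gives 24.7% in south-west and 13.7% in east, so south-west finishes higher.

    reagent + left-handed substrate → left-handed product (k = 0.225 M⁻¹ min⁻¹)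
    reagent + right-handed substrate → right-handed product (k = 0.116 M⁻¹ min⁻¹)
    left-handed substrate + racemization catalyst ⇌ right-handed substrate + racemization catalyst, rate k3*[racemization catalyst]*[left-handed substrate] forward; the back reaction follows from the equilibrium constant (k = 65.5 M⁻¹ min⁻¹)
    reagent ⇌ dormant form (K = 0.208, k = 0.0363 min⁻¹)
    2 racemization catalyst → spent catalyst (k = 28.5 M⁻¹ min⁻¹)
    racemization catalyst + added ligand ⇌ idle complex, settled at all times (K = 1180 M⁻¹)

Taking the two hands left as the fraction left, as we did for the readings, south-west ends at a balance ratio of 4.22, above the winter reading of 2.31, with 33.1% of its catalyst charge free. In south-west the forward racemization of left-handed substrate alone, with concentrations as charged, has a half-life of 22 min, short against 80 min.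

Take the neighbour, south-west with 0.96 M of reagent: catalyst again stands at 33.1% of its charge, the reagent left, dormant form counted, is 0.0461% of the south-west charge of 1.60 M, and the ratio gives 0.195%. The computed excess is 4.37%, lower than south-west but above that value, so here the ratio gives the direction and not the number.

The numbers in the tables were generated by integration for substances that don't exist, and the scatter is random.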